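**Bench rule.** Temperature first: the rule of thumb at the bench says that 10 K more runs a flask twice as fast, and that a chain reaction goes with the square root of its initiator. Here are the flasks, the earlier runs and the questions.

all flasks: G 0.80 M

|  | D | E | temperature | remark | time |
|---|---|---|---|---|---|
| south | 8 mM | 2.5 mol% | 35 °C | run made earlier |  |
| south-east | 8 mM | 10 mol% | 62 °C | run made earlier |  |
| north-west | 16 mM | 5 mol% | 35 °C | run made earlier |  |
| delta | 8.00 mM | 5 mol% | 55 °C |  | 15 min |
| gamma | 8.00 mM | 5 mol% | 85 °C |  | 15 min |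
| zeta | 8.00 mM | 5 mol% | 70 °C |  | 15 min |
| beta | 8.00 mM | 5 mol% | 40 °C |  | 15 min |

| run | time / min | X / % | G / % |
|---|---|---|---|
| south | 5.00 | 0 | 102 |
| south | 15.0 | 0 | 99 |
| south | 25.0 | 1 | 99 |
| south | 40.0 | 2 | 100 |
| south-east | 1.33 | 0 | 100 |
| south-east | 3.00 | 1 | 98 |
| south-east | 6.00 | 4 | 98 |
| south-east | 15.0 | 13 | 87 |
| north-west | 4.00 | 2 | 101 |
| north-west | 8.00 | 0 | 102 |
| north-west | 15.0 | 1 | 101 |
| north-west | 40.0 | 2 | 102 |

(standard deviation of a reading: 1.5 percentage points)



* the best flask by amount of X, in percent of the G charged; "all alike" if 1.5 percentage points covers them all (delta / gamma / zeta / beta / all alike)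
* amount of X at the end, in percent of the G charged, delta
* amount of X at the end, in percent of the G charged, gamma
* amount of X at the end, in percent of the G charged, zeta
* amount of X at the end, in percent of the G charged, beta

**The readings.** In the south and north-west runs at 35 °C, X reaches 2 % at 40.0 min. The south-east run waits, then climbs from 4 % at 6.00 min to 13 % at 15.0 min. I read that wait as D removing chain starts before X can grow. Carrying the last south-east reading to gamma by the bench rule, I get 45.3 %.

**The border.** The rule speaks of speed, so write the balance of D, which I take for an inhibitor, charged at 8.00 mM, less than the 40.0 mM of E. Assume that each E gives one start and each D removes one. The toll τ, the fraction of the E charge that D takes, is then 0.200 in gamma, and 0.100 in the south-east run. The surplus S, the chain starts left once D is paid, is 32.0 mM in gamma. With τ below 1, the E charge can pay for D; at 1, S is zero, and there I set the border of the rule.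

**The forecast.** It names gamma as best, with delta 2 %, gamma 25 %, zeta 18 % and beta 0 %. At gamma it expects that “E burns out within minutes (dead-end)”. We part there: my rule gives 45.3 %.

**The result.** The flasks give delta 1.92 %, gamma 50.8 %, zeta 17.0 % and beta 0.145 %, so the best is gamma.

    G + L → X + L, rate k1*[L]*[G] (k = 1.10 M⁻¹ min⁻¹, Ea = 51.0 kJ mol⁻¹)
    L + X → J (k = 0.0520 M⁻¹ min⁻¹, Ea = 90.0 kJ mol⁻¹)
    G + Z → L + X (k = 1.22 M⁻¹ min⁻¹, Ea = 71.0 kJ mol⁻¹)
    L + D → Q (k = 88.6 M⁻¹ min⁻¹, Ea = 67.0 kJ mol⁻¹)
    E → Z (k = 0.0828 min⁻¹, Ea = 103 kJ mol⁻¹)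
    (constants at 70 °C)

**Not at rest.** At 15.0 min, gamma is still moving: L stands at 0.0178 M, J at 1.75 %, and its slowest mode has a half-life of 11.2 min. At 150 min, X in gamma has reached 65.9 %, up by 15 percentage points, and G stands at 30.1 %, with L down to 2.11 × 10⁻⁸ M. J is then 4.00 % of the G charged, or 32.0 mM, about the surplus S of 32.0 mM. A neighbour of gamma with 0.20 M of G and 0.0400 equiv of D has a surplus of 2.00 mM, and at 15.0 min it shows L at 0.00190 M and X at 9.81 %.

The runs are simulated with constants of no real substance.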